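**Retrosynthetic overview**
- The target is a hexasubstituted benzene, its only ring. The plan rests on the adjacent C(OH)–C(OH) pair and the C–CH3 carbon para to one of these carbons. These three atoms coincide with C4, C5 and C2 of a 5-oxygenated 2-methyl-4-pyranone. Five ring carbons and both oxygens therefore come ready-made, and only ring atom O1 has to be traded for the C–Br carbon between C–CH3 and the neighbouring C–Br.
- Endgame disconnections: the two C–Br bonds ortho to the hydroxyls (bromination of the free catechol, last), the two O–CH3 bonds (BBr3), and the third C–Br bond (Sandmeyer exchange, traced back through NH2 to NO2).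
- Key disconnection: both C–C bonds at the nitro-bearing carbon, which leads to nitromethane and allomaltol methyl ether. The pyranone ring opens and the benzene ring closes in one operation, the only ring formation of the route.
- The pyranone comes from kojic acid by deoxygenation of CH2OH to CH3 (SOCl2, then Zn/HCl) and O-methylation.

Key step: step 4

Remark on the chemistry: the target has no stereogenic element, so no step controls configuration; the phenol released in the key step is capped as a second methyl ether before nitro reduction, because a free para-aminophenol would be oxidised by nitrous acid and its diazonium salt would collapse to a quinone diazide.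

Step 1
Reactants: 1 kojic acid (5-hydroxy-2-(hydroxymethyl)-4H-pyran-4-one)
Product: 2 chlorokojic acid (2-(chloromethyl)-5-hydroxy-4H-pyran-4-one)
Conditions: SOCl2 (neat), rt
Reagents that add atoms: thionyl chloride, ClS(Cl)=O
Why: Chlorodehydroxylation through the chlorosulfite ester (SN2-type collapse) converts only the primary, allylic-type CH2OH, because the enolic 5-OH sits on an sp2 carbon and cannot be displaced.

Step 2
Reactants: 2 chlorokojic acid
Product: 3 allomaltol (5-hydroxy-2-methyl-4H-pyran-4-one)
Conditions: Zn dust, conc. HCl, H2O, 60–70 °C
Reagents that add atoms: none
Why: Zinc–acid reductive dehalogenation: electron transfer to the C–Cl bond, which is activated as a vinylogous alpha-halo ketone, and protonation of the resulting dienolate at the exocyclic carbon give the methyl group, while the pyranone ring is not reduced under these conditions.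

Step 3
Reactants: 3 allomaltol
Product: 4 allomaltol methyl ether (5-methoxy-2-methyl-4H-pyran-4-one)
Conditions: MeI, K2CO3, acetone, reflux
Reagents that add atoms: iodomethane, CI
Why: Williamson ether synthesis on the acidic enol, needed because a free 5-OH would be deprotonated in step 4 to an electron-rich anion that no longer accepts a nucleophile.

Step 4
Reactants: 4 allomaltol methyl ether; 5 nitromethane
Product: 7 2-methoxy-5-methyl-4-nitrophenol, via open-chain nitro dione 6 (not isolated)
Conditions: MeNO2 (5 equiv), KOtBu (3 equiv), t-BuOH, reflux; then aq HCl
Reagents that add atoms: none
Why: Potassium methanenitronate adds in conjugate fashion to an alpha carbon of the pyranone, most likely the unsubstituted C6, and the 2H-pyran enolate so formed breaks its C6–O1 bond (retro-oxa-Michael, equally a 6π electrocyclic opening) to give the salt of open-chain nitro dione 6. Deprotonation of its CH2NO2 group gives a delocalised nitronate in which the C5=C6 geometry can equilibrate, and the nitronate carbon attacks the freed methyl ketone carbonyl (old C2) in an intramolecular Henry reaction, a 6-exo-trig closure of the only ring that is formed; loss of water and enolisation of the old C4 carbonyl then aromatise the ring, so that two C–C bonds (to old C6 and old C2) are made and O1 leaves as water. The closest known reaction type is the KOtBu-mediated recyclisation of 2,6-dialkyl-4-pyranones with nitromethane to 4-nitrophenols, the neutral counterpart of the pyrylium-to-nitroarene conversion; the present pyranone differs by a 5-alkoxy donor and one free alpha position, and the routine exchange of O1 for nitrogen when 3-alkoxy-4-pyranones meet primary amines shows that this pattern accepts nucleophiles at the alpha carbons and opens. The step needs attack at an alpha carbon and not at C4: addition to the C4 carbonyl is reversible and has no productive exit, whereas attack at C2 in place of C6 opens to an isomeric chain whose nitronate closes on the aldehyde carbon to the same arene, so regioisomers cannot arise. Methylation of the 5-hydroxyl in step 3 secures the reactivity, since a free enol would be deprotonated to an anion that repels the nitronate. No stereocentre is created, and formation of the stabilised para-nitrophenolate makes the last event irreversible and pulls the preceding equilibria forward.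

Step 5
Reactants: 7 2-methoxy-5-methyl-4-nitrophenol
Product: 8 1,2-dimethoxy-4-methyl-5-nitrobenzene
Conditions: MeI, K2CO3, DMF, rt to 40 °C
Reagents that add atoms: iodomethane, CI
Why: Williamson ether synthesis on the acidic para-nitrophenol, which masks the oxygen through steps 6 and 7 and costs no extra deprotection since both methyl ethers fall in step 8.

Step 6
Reactants: 8 1,2-dimethoxy-4-methyl-5-nitrobenzene
Product: 9 4,5-dimethoxy-2-methylaniline
Conditions: H2 (1 atm), 10% Pd/C, EtOH, rt
Reagents that add atoms: none
Why: Catalytic hydrogenation of an aromatic nitro group to the aniline, placed before any bromine is on the ring so that hydrodehalogenation cannot interfere.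

Step 7
Reactants: 9 4,5-dimethoxy-2-methylaniline
Product: 11 1-bromo-4,5-dimethoxy-2-methylbenzene, via arenediazonium bromide 10 (not isolated)
Conditions: NaNO2, 48% aq HBr, 0 °C; then CuBr, 48% aq HBr, 0 to 60 °C
Reagents that add atoms: hydrogen bromide, Br (source of the ring bromine and of the counter-ion of 10, relayed by CuBr, Br[Cu], which is regenerated); sodium nitrite, [Na+].[O-]N=O (second nitrogen of 10)
Why: Diazotisation followed by the Sandmeyer reaction: monovalent copper reduces the diazonium ion to an aryl radical with loss of N2, and the radical takes bromine from the divalent copper bromide so formed, which puts Br on exactly the carbon that nitromethane supplied.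

Step 8
Reactants: 11 1-bromo-4,5-dimethoxy-2-methylbenzene
Product: 12 4-bromo-5-methylbenzene-1,2-diol
Conditions: BBr3 (3 equiv), CH2Cl2, −78 °C to rt; then H2O
Reagents that add atoms: none
Why: Lewis-acid ether cleavage: BBr3 binds each methoxy oxygen, bromide removes the methyl group by SN2 attack, and hydrolysis of the aryl borate frees the catechol, the aryl bromide and the ring methyl being inert.

Step 9
Reactants: 12 4-bromo-5-methylbenzene-1,2-diol
Product: 13 3,4,6-tribromo-5-methylbenzene-1,2-diol (target)
Conditions: Br2 (2.1 equiv), AcOH, dark, 0 °C to rt
Reagents that add atoms: bromine, BrBr
Why: Electrophilic aromatic bromination (SEAr) of a strongly activated catechol whose only two free ring positions each lie ortho to a hydroxyl, so exhaustive substitution can give just one product, the target.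

**Compound list**
1 | kojic acid, 5-hydroxy-2-(hydroxymethyl)-4H-pyran-4-one | OCC1=CC(=O)C(O)=CO1 | starting material
2 | chlorokojic acid, 2-(chloromethyl)-5-hydroxy-4H-pyran-4-one | ClCC1=CC(=O)C(O)=CO1 | intermediate
3 | allomaltol, 5-hydroxy-2-methyl-4H-pyran-4-one | CC1=CC(=O)C(O)=CO1 | intermediate
4 | allomaltol methyl ether, 5-methoxy-2-methyl-4H-pyran-4-one | COC1=COC(C)=CC1=O | intermediate
5 | nitromethane | C[N+](=O)[O-] | starting material
6 | open-chain nitro dione, (5E)-5-methoxy-7-nitrohept-5-ene-2,4-dione (present as its potassium salt; the isomer with the acyl carbon and CH2NO2 cis, which can close) | CC(=O)CC(=O)/C(OC)=C\C[N+](=O)[O-] | intermediate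
7 | 2-methoxy-5-methyl-4-nitrophenol | COc1cc([N+](=O)[O-])c(C)cc1O | intermediate
8 | 1,2-dimethoxy-4-methyl-5-nitrobenzene | COc1cc(C)c([N+](=O)[O-])cc1OC | intermediate
9 | 4,5-dimethoxy-2-methylaniline | COc1cc(C)c(N)cc1OC | intermediate
10 | arenediazonium bromide, 4,5-dimethoxy-2-methylbenzenediazonium bromide | COc1cc(C)c([N+]#N)cc1OC.[Br-] | intermediate
11 | 1-bromo-4,5-dimethoxy-2-methylbenzene | COc1cc(C)c(Br)cc1OC | intermediate
12 | 4-bromo-5-methylbenzene-1,2-diol | Cc1cc(O)c(O)cc1Br | intermediate
13 | 3,4,6-tribromo-5-methylbenzene-1,2-diol | Cc1c(Br)c(O)c(O)c(Br)c1Br | target

Total step count: 9
Longest linear sequence: 9 steps (kojic acid 1 to target 13; nitromethane 5 enters at step 4)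

**Steps most likely to fail**

**Step 4 (key step).**
- What may go wrong: the 5-methoxy group feeds electron density onto C6, so nitronate addition may be too slow to compete with base-induced self-condensation of nitromethane. The opened chain may also fragment by retro-Claisen cleavage before the carbon–carbon closure.
- Fallback (a cationic electrophile in place of the neutral one): it sets out from 4. O-methylation at the carbonyl oxygen with methyl trifluoromethanesulfonate in CH2Cl2 gives 4,5-dimethoxy-2-methylpyrylium trifluoromethanesulfonate F1.
- This much more electrophilic cation is treated with nitromethane 5 and KOtBu in t-BuOH (pyrylium-to-nitroarene ring transformation). Attack is expected at C6, the only unsubstituted alpha position. Opening, Henry closure and dehydration should then give the dimethyl ether directly.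
- The fallback comes back to the route at 8 and makes step 5 unnecessary. Attack at C4 followed by loss of methanol is the side path to watch there.

**Step 7.**
- What may go wrong: the electron-rich diazonium ion is reduced only sluggishly by monovalent copper, so hydrolysis to the phenol, azo coupling with unreacted aniline and hydrogen abstraction by the aryl radical may outrun bromine transfer. Adventitious ring bromination at the two free positions would be harmless, since both carry bromine in the target.
- Fallback (C–Br bond by electrophilic substitution instead of radical exchange): it sets out from 9, which is diazotised to 10 as in step 7 and then deliberately reduced with aqueous H3PO2 at 0 °C to rt. This gives 1,2-dimethoxy-4-methylbenzene F2.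
- N-bromosuccinimide in MeCN then brominates F2 at the position para to one methoxy group and ortho to the methyl group. The fallback comes back to the route at 11.

**Step 9.**
- What may go wrong: bromine may oxidise the catechol to the ortho-quinone faster than it substitutes the second, more hindered position, and the quinone may add HBr or decompose.
- Fallback (bromination while the oxygens are masked): it sets out from 11, which is treated with excess Br2 and catalytic FeBr3 in CHCl3 at reflux to give 1,2,4-tribromo-5,6-dimethoxy-3-methylbenzene F3.
- BBr3 in CH2Cl2, as in step 8, then cleaves both ethers. The fallback comes back to the route at the target 13.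

**Further compounds**
F1 | step 4 | 4,5-dimethoxy-2-methylpyrylium trifluoromethanesulfonate | COc1cc(C)[o+]cc1OC.[O-]S(=O)(=O)C(F)(F)F
F2 | step 7 | 1,2-dimethoxy-4-methylbenzene | COc1ccc(C)cc1OC
F3 | step 9 | 1,2,4-tribromo-5,6-dimethoxy-3-methylbenzene | COc1c(Br)c(C)c(Br)c(Br)c1OC
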